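**Plan**

1. Retrosynthesis: (a) the C1–C6 bond of the 2,6,6-trimethylcyclohexene (chain-bearing olefinic carbon to CMe2 carbon) is cut by a retro cation–olefin cyclisation; (b) the C1=C2 alkene of the hexadienyl chain is cut by a Julia–Lythgoe disconnection into a chroman-2-carbaldehyde and (2E,6E)-farnesyl phenyl sulfone; (c) the chromane C4–C4a bond is cut by a B-alkyl Suzuki disconnection; (d) the chromane C2–O bond is cut by a palladium-allyl etherification of isoprene monoepoxide.
2. Enabling feature: ring carbons C1=C2(Me) and C6(Me)2 of the cyclohexene, linked by the three CH2 groups C3–C5, are the folded terminal head-to-tail 1,5-diene of a farnesyl chain. The ring is what a tertiary cation at C6 and the C1=C2 alkene give on closure, as in the presumed biosynthesis.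
3. Forward order: the benzene ring is bought, the dihydropyran ring is closed in step 2, the C15 chain is joined in step 5, the cyclohexene ring is closed last in step 6, the diene is unveiled in step 7 and the ester is hydrolysed in step 8.
4. Helpers: the β-acetoxy sulfone left by the first half of the Julia–Lythgoe reaction is kept through the acid step. There it stands in for the acid-labile dienyl aryl ether and disables the alkene that could close a second ring; it is removed in step 7.
5. Stereochemistry: C2 (R) comes from the ligand-controlled palladium-catalysed etherification in step 1 and, being quaternary, cannot epimerise. The 3E alkene is carried in from farnesyl bromide, the 1E alkene is set by the Julia–Lythgoe elimination, and the geometry of the alkene consumed in the ring closure is irrelevant.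

Key step: step 6

Assumption: the (S,S)-configured ligand in step 1 is taken to deliver the (R)-ether; the sense of induction is to be confirmed on the first batch, and the (R,R)-ligand is used instead if it proves opposite.

**Route**

Step 1
Reactants: 1 methyl 3-bromo-4-hydroxybenzoate; 2 racemic 2-methyl-2-vinyloxirane (isoprene monoepoxide)
Product: 3 methyl 3-bromo-4-{[(2R)-1-hydroxy-2-methylbut-3-en-2-yl]oxy}benzoate
Conditions: Pd2(dba)3·CHCl3 (1 mol %), (S,S)-DACH-naphthyl Trost ligand (3 mol %), CH2Cl2, 0 °C to rt, 2 added slowly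
Reagents that add atoms: none
Why: Palladium-catalysed asymmetric allylic etherification of a vinyl epoxide (dynamic kinetic asymmetric transformation): ionisation of 2 gives rapidly interconverting π-allylpalladium alkoxides, and ligand-controlled, alkoxide-directed delivery of the phenol to the tertiary allyl terminus should set the quaternary C–O stereocentre as (R) from both enantiomers of 2.

Step 2
Reactants: 3 methyl 3-bromo-4-{[(2R)-1-hydroxy-2-methylbut-3-en-2-yl]oxy}benzoate
Product: 5 methyl (2R)-2-(hydroxymethyl)-2-methyl-3,4-dihydro-2H-chromene-6-carboxylate, via B-alkyl-9-BBN adduct 4 (not isolated)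
Conditions: 9-BBN (2.5 equiv, the excess covers any O–B bond formation at the free hydroxyl), THF, 0 °C to rt; then Pd(dppf)Cl2 (5 mol %), K3PO4, DMF–H2O, 60 °C
Reagents that add atoms: none
Why: Anti-Markovnikov hydroboration of the vinyl group followed by intramolecular B-alkyl Suzuki–Miyaura coupling with the ortho bromide should close the six-membered dihydropyran ring without touching the quaternary stereocentre.

Step 3
Reactants: 5 methyl (2R)-2-(hydroxymethyl)-2-methyl-3,4-dihydro-2H-chromene-6-carboxylate
Product: 6 methyl (2R)-2-formyl-2-methyl-3,4-dihydro-2H-chromene-6-carboxylate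
Conditions: Dess–Martin periodinane, CH2Cl2, rt
Reagents that add atoms: none
Why: Dess–Martin oxidation of the neopentyl-type primary alcohol; the aldehyde has no α-hydrogen and so can neither enolise nor epimerise.

Step 4
Reactants: 7 (2E,6E)-farnesyl bromide
Product: 8 (2E,6E)-farnesyl phenyl sulfone
Conditions: PhSO2Na, DMF, rt
Reagents that add atoms: sodium benzenesulfinate, [Na+].[O-]S(=O)c1ccccc1
Why: SN2 S-alkylation of the sulfinate by the primary allylic bromide, with both alkene geometries retained.

Step 5
Reactants: 8 (2E,6E)-farnesyl phenyl sulfone; 6 methyl (2R)-2-formyl-2-methyl-3,4-dihydro-2H-chromene-6-carboxylate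
Product: 11 methyl (2R)-2-[(3E,7E)-1-acetoxy-4,8,12-trimethyl-2-(phenylsulfonyl)trideca-3,7,11-trien-1-yl]-2-methyl-3,4-dihydro-2H-chromene-6-carboxylate (diastereomer mixture), via lithiated sulfone 9 (not isolated), via lithium alkoxide 10 (not isolated)
Conditions: n-BuLi, THF, −78 °C; then 6, −78 °C; then Ac2O, −78 °C to rt
Reagents that add atoms: acetic anhydride, CC(=O)OC(C)=O
Why: First half of the Julia–Lythgoe olefination: the α-sulfonyl allyl anion adds through its α-carbon to the non-enolisable aldehyde and the alkoxide is trapped as the acetate before it can revert; the two new centres form unselectively and are both destroyed in step 7.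

Step 6
Reactants: 11 methyl (2R)-2-[(3E,7E)-1-acetoxy-4,8,12-trimethyl-2-(phenylsulfonyl)trideca-3,7,11-trien-1-yl]-2-methyl-3,4-dihydro-2H-chromene-6-carboxylate
Product: 13 methyl (2R)-2-[(3E)-1-acetoxy-4-methyl-2-(phenylsulfonyl)-6-(2,6,6-trimethylcyclohex-1-en-1-yl)hex-3-en-1-yl]-2-methyl-3,4-dihydro-2H-chromene-6-carboxylate (diastereomer mixture), via cyclohexyl cation 12 (not isolated)
Conditions: conc. H2SO4 (3 equiv), AcOH–CH2Cl2, 15 °C, continued until the olefin isomers have converged; ice-water quench
Reagents that add atoms: none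
Why: Markovnikov protonation of the terminal 11,12-alkene of 11 gives the tertiary cation at C12, which is captured by the 7,8-alkene through a chair-like transition state to give cyclohexyl cation 12; loss of the proton from the ring carbon that bears the chain gives the tetrasubstituted alkene, while the kinetically formed endocyclic trisubstituted and exocyclic isomers re-enter through 12 until the most substituted olefin predominates. The closest known reaction type is the acid-mediated head-to-tail monocyclisation of a geranyl terminus (pseudoionone to ionone, geranyl sulfone to cyclogeranyl sulfone), the laboratory counterpart of the terpene-cyclase event presumed for this skeleton. The cyclohexene ring is closed in the 6-endo-trig mode with respect to the 7,8-alkene. No stereocentre is created, and because both carbons of the 7,8-alkene end up in the ring olefin, the geometry of that alkene and every positional olefin isomer converge on one product. The step needs initiation at the remote diene only, termination after one ring, no ionisation of the chromane C2–O bond and the tetrasubstituted position for the double bond. The first three are secured by the allylic phenylsulfonyl group and the branching at C1 and C2 of the side chain, which deactivate and shield the 3,4-alkene towards both protonation and attack on 12, and by the β-acetoxy group and the ester-bearing arene, which retard heterolysis of the tertiary aryl ether; the last rests on thermodynamic control.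

Step 7
Reactants: 13 methyl (2R)-2-[(3E)-1-acetoxy-4-methyl-2-(phenylsulfonyl)-6-(2,6,6-trimethylcyclohex-1-en-1-yl)hex-3-en-1-yl]-2-methyl-3,4-dihydro-2H-chromene-6-carboxylate
Product: 14 methyl (2R)-2-methyl-2-[(1E,3E)-4-methyl-6-(2,6,6-trimethylcyclohex-1-en-1-yl)hexa-1,3-dien-1-yl]-3,4-dihydro-2H-chromene-6-carboxylate
Conditions: sodium amalgam (6% Na(Hg)), Na2HPO4, THF–MeOH (3:1), −20 °C
Reagents that add atoms: none
Why: Julia–Lythgoe reductive elimination: electron transfer cleaves the C–S bond and the β-acetate is expelled, so all diastereomers of 13 should converge on the (E)-disubstituted alkene favoured by the quaternary C2 substituent, which unveils the (1E,3E)-diene with the 3E geometry carried over.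

Step 8
Reactants: 14 methyl (2R)-2-methyl-2-[(1E,3E)-4-methyl-6-(2,6,6-trimethylcyclohex-1-en-1-yl)hexa-1,3-dien-1-yl]-3,4-dihydro-2H-chromene-6-carboxylate
Product: 15 (2R)-2-methyl-2-[(1E,3E)-4-methyl-6-(2,6,6-trimethylcyclohex-1-en-1-yl)hexa-1,3-dien-1-yl]-3,4-dihydro-2H-chromene-6-carboxylic acid
Conditions: LiOH·H2O, THF–MeOH–H2O, 40 °C; then 1 M HCl to pH 4, 0 °C
Reagents that add atoms: lithium hydroxide, [Li+].[OH-]
Why: Saponification of the aryl methyl ester; the tertiary dienyl aryl ether is stable to base, and the acid is liberated cold at pH 4 so that the pentadienylic C–O bond is not ionised.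

**Compound list**

1 | methyl 3-bromo-4-hydroxybenzoate | COC(=O)c1ccc(O)c(Br)c1 | starting material
2 | 2-methyl-2-vinyloxirane (isoprene monoepoxide), racemic | C=CC1(C)CO1 | starting material
3 | methyl 3-bromo-4-{[(2R)-1-hydroxy-2-methylbut-3-en-2-yl]oxy}benzoate | OC[C@@](Oc1ccc(C(=O)OC)cc1Br)(C)C=C | intermediate
4 | methyl 4-{[(2R)-4-(9-borabicyclo[3.3.1]nonan-9-yl)-1-hydroxy-2-methylbutan-2-yl]oxy}-3-bromobenzoate (B-alkyl-9-BBN adduct, not isolated) | OC[C@@](Oc1ccc(C(=O)OC)cc1Br)(C)CCB1C2CCCC1CCC2 | intermediate
5 | methyl (2R)-2-(hydroxymethyl)-2-methyl-3,4-dihydro-2H-chromene-6-carboxylate | OC[C@@]1(C)CCc2cc(C(=O)OC)ccc2O1 | intermediate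
6 | methyl (2R)-2-formyl-2-methyl-3,4-dihydro-2H-chromene-6-carboxylate | O=C[C@@]1(C)CCc2cc(C(=O)OC)ccc2O1 | intermediate
7 | (2E,6E)-farnesyl bromide, (2E,6E)-1-bromo-3,7,11-trimethyldodeca-2,6,10-triene | BrC/C=C(C)/CC/C=C(C)/CCC=C(C)C | starting material
8 | (2E,6E)-farnesyl phenyl sulfone, {[(2E,6E)-3,7,11-trimethyldodeca-2,6,10-trien-1-yl]sulfonyl}benzene | O=S(=O)(C/C=C(C)/CC/C=C(C)/CCC=C(C)C)c1ccccc1 | intermediate
9 | lithium (2E,6E)-3,7,11-trimethyl-1-(phenylsulfonyl)dodeca-2,6,10-trien-1-ide (lithiated 8, not isolated) | [Li]C(/C=C(C)/CC/C=C(C)/CCC=C(C)C)S(=O)(=O)c1ccccc1 | intermediate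
10 | lithium alkoxide adduct of 9 and 6 (diastereomer mixture, not isolated) | [Li]OC(C(/C=C(C)/CC/C=C(C)/CCC=C(C)C)S(=O)(=O)c1ccccc1)[C@@]1(C)CCc2cc(C(=O)OC)ccc2O1 | intermediate
11 | methyl (2R)-2-[(3E,7E)-1-acetoxy-4,8,12-trimethyl-2-(phenylsulfonyl)trideca-3,7,11-trien-1-yl]-2-methyl-3,4-dihydro-2H-chromene-6-carboxylate (diastereomer mixture at C1 and C2 of the side chain) | CC(=O)OC(C(/C=C(C)/CC/C=C(C)/CCC=C(C)C)S(=O)(=O)c1ccccc1)[C@@]1(C)CCc2cc(C(=O)OC)ccc2O1 | intermediate
12 | 2,6,6-trimethyl-1-substituted cyclohexyl cation formed by ring closure of protonated 11 (not isolated) | CC(=O)OC(C(/C=C(C)/CCC1[C+](C)CCCC1(C)C)S(=O)(=O)c1ccccc1)[C@@]1(C)CCc2cc(C(=O)OC)ccc2O1 | intermediate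
13 | methyl (2R)-2-[(3E)-1-acetoxy-4-methyl-2-(phenylsulfonyl)-6-(2,6,6-trimethylcyclohex-1-en-1-yl)hex-3-en-1-yl]-2-methyl-3,4-dihydro-2H-chromene-6-carboxylate (diastereomer mixture at C1 and C2 of the side chain) | CC(=O)OC(C(/C=C(C)/CCC1=C(C)CCCC1(C)C)S(=O)(=O)c1ccccc1)[C@@]1(C)CCc2cc(C(=O)OC)ccc2O1 | intermediate
14 | methyl (2R)-2-methyl-2-[(1E,3E)-4-methyl-6-(2,6,6-trimethylcyclohex-1-en-1-yl)hexa-1,3-dien-1-yl]-3,4-dihydro-2H-chromene-6-carboxylate | CC1=C(CC/C(C)=C/C=C/[C@@]2(C)CCc3cc(C(=O)OC)ccc3O2)C(C)(C)CCC1 | intermediate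
15 | (2R)-2-methyl-2-[(1E,3E)-4-methyl-6-(2,6,6-trimethylcyclohex-1-en-1-yl)hexa-1,3-dien-1-yl]-3,4-dihydro-2H-chromene-6-carboxylic acid | CC1=C(CC/C(C)=C/C=C/[C@@]2(C)CCc3cc(C(=O)O)ccc3O2)C(C)(C)CCC1 | target

**Count**

Total steps: 8. Longest linear sequence: 7 steps (steps 1, 2, 3, 5, 6, 7, 8); the sulfone branch contributes step 4.

**Steps most likely to fail**

Step 6. Three processes threaten it: capture of cation 12 by the 3,4-alkene before proton loss (a second ring closure), incomplete migration of the double bond into the tetrasubstituted position, and reversible acid-induced opening of the chromane at C2 with loss of enantiomeric purity. The fallback buys the ring instead of making it; it sets out from aldehyde 6 and comes back at 13. Commercial 4-(2,6,6-trimethylcyclohex-1-en-1-yl)butan-2-one is homologated with triethyl phosphonoacetate and NaH (Horner–Wadsworth–Emmons) to ethyl (2E)-3-methyl-5-(2,6,6-trimethylcyclohex-1-en-1-yl)pent-2-enoate F1, the minor 2Z isomer being removed by chromatography. DIBAL-H reduces it to (2E)-3-methyl-5-(2,6,6-trimethylcyclohex-1-en-1-yl)pent-2-en-1-ol F2. PBr3 gives 2-[(3E)-5-bromo-3-methylpent-3-en-1-yl]-1,3,3-trimethylcyclohex-1-ene F3, and PhSO2Na in DMF gives {[(2E)-3-methyl-5-(2,6,6-trimethylcyclohex-1-en-1-yl)pent-2-en-1-yl]sulfonyl}benzene F4. This sulfone is deprotonated with n-BuLi to the lithiated sulfone F5, added to 6 to give the lithium alkoxide F6 and acetylated in the same flask as in step 5, which delivers 13.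

Step 1. The product is itself a tertiary allyl ether of an acidic phenol, so zerovalent palladium may re-ionise it; repeated ionisation would drain the branched ether into the linear regioisomer and erode the enantiomeric purity, and the sense of induction rests on the stated assumption. The fallback sets out from 2 and comes back at 3; it sets the stereocentre with an oxygen nucleophile whose adduct cannot re-ionise and forms the aryl–oxygen bond afterwards by nucleophilic aromatic substitution. Racemic 2 is opened under the same palladium and ligand system with NaHCO3 and catalytic Et3B in CH2Cl2–H2O to give (2R)-2-methylbut-3-ene-1,2-diol F7. The primary hydroxyl is tritylated (TrCl, pyridine) to give (2R)-2-methyl-1-(triphenylmethoxy)but-3-en-2-ol F8. Its potassium alkoxide (KHMDS, THF, 0 °C) displaces fluoride from commercial methyl 3-bromo-4-fluorobenzoate, activated by the para ester, to give methyl 3-bromo-4-{[(2R)-2-methyl-1-(triphenylmethoxy)but-3-en-2-yl]oxy}benzoate F9. 80% aqueous AcOH at rt removes the trityl group and returns 3.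

Step 7. Electron transfer from the amalgam to the aromatic ester may compete with C–S cleavage, and methoxide formed in the flask may strip the acetate and trigger retro-addition to aldehyde and sulfone. The fallback sets out from 13 and comes back at 14; it separates elimination from reduction so that the reductant meets only a vinyl sulfone, which accepts an electron far more readily than the ester. DBU in THF at rt removes acetic acid by an E1cB elimination to give methyl (2R)-2-methyl-2-[(3E)-4-methyl-2-(phenylsulfonyl)-6-(2,6,6-trimethylcyclohex-1-en-1-yl)hexa-1,3-dien-1-yl]-3,4-dihydro-2H-chromene-6-carboxylate F10, either geometry at the new alkene being acceptable. SmI2 with DMPU and MeOH in THF at −78 °C then cleaves the alkenyl sulfone reductively, the alkenyl intermediate relaxing to the E geometry, and gives 14.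

**Further compounds**

F1 | step 6 | ethyl (2E)-3-methyl-5-(2,6,6-trimethylcyclohex-1-en-1-yl)pent-2-enoate | CCOC(=O)/C=C(C)/CCC1=C(C)CCCC1(C)C
F2 | step 6 | (2E)-3-methyl-5-(2,6,6-trimethylcyclohex-1-en-1-yl)pent-2-en-1-ol | OC/C=C(C)/CCC1=C(C)CCCC1(C)C
F3 | step 6 | 2-[(3E)-5-bromo-3-methylpent-3-en-1-yl]-1,3,3-trimethylcyclohex-1-ene | BrC/C=C(C)/CCC1=C(C)CCCC1(C)C
F4 | step 6 | {[(2E)-3-methyl-5-(2,6,6-trimethylcyclohex-1-en-1-yl)pent-2-en-1-yl]sulfonyl}benzene | O=S(=O)(C/C=C(C)/CCC1=C(C)CCCC1(C)C)c1ccccc1
F5 | step 6 | lithium (2E)-3-methyl-1-(phenylsulfonyl)-5-(2,6,6-trimethylcyclohex-1-en-1-yl)pent-2-en-1-ide (lithiated F4) | [Li]C(/C=C(C)/CCC1=C(C)CCCC1(C)C)S(=O)(=O)c1ccccc1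
F6 | step 6 | lithium alkoxide adduct of F5 and 6 (diastereomer mixture) | [Li]OC(C(/C=C(C)/CCC1=C(C)CCCC1(C)C)S(=O)(=O)c1ccccc1)[C@@]1(C)CCc2cc(C(=O)OC)ccc2O1
F7 | step 1 | (2R)-2-methylbut-3-ene-1,2-diol | OC[C@@](O)(C)C=C
F8 | step 1 | (2R)-2-methyl-1-(triphenylmethoxy)but-3-en-2-ol | C(OC(c1ccccc1)(c1ccccc1)c1ccccc1)[C@@](O)(C)C=C
F9 | step 1 | methyl 3-bromo-4-{[(2R)-2-methyl-1-(triphenylmethoxy)but-3-en-2-yl]oxy}benzoate | C(OC(c1ccccc1)(c1ccccc1)c1ccccc1)[C@@](Oc1ccc(C(=O)OC)cc1Br)(C)C=C
F10 | step 7 | methyl (2R)-2-methyl-2-[(3E)-4-methyl-2-(phenylsulfonyl)-6-(2,6,6-trimethylcyclohex-1-en-1-yl)hexa-1,3-dien-1-yl]-3,4-dihydro-2H-chromene-6-carboxylate | CC1=C(CC/C(C)=C/C(=C[C@@]2(C)CCc3cc(C(=O)OC)ccc3O2)S(=O)(=O)c2ccccc2)C(C)(C)CCC1
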